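What share of the substrate has reacted after 25 h, and how much of it stands as isomer of the product, when the reagent charge is set below that of the earlier cedar run?

- cedar: substrate 2 M; reagent 1.5 M; run made earlier
- flask: substrate 2.0 M; reagent 1.00 M; time 25 h

cedar run (percent of the substrate charged)

| time / h | substrate / % | isomer of the product / % | target / % |
|---|---|---|---|
| 0.250 | 48.1 | 35.9 | 6.5 |
| 0.833 | 31.2 | 67.6 | 1.1 |
| 1.33 | 26.8 | 71.8 | 0.3 |
| 2.00 | 25.7 | 73.8 | 1.0 |
| 3.00 | 24.9 | 74.7 | 0.3 |
| 4.00 | 25.4 | 75.3 | 0 |
| 5.00 | 25.0 | 74.3 | 0 |

(scatter of a reading: 0.5 percentage points)

* conversion of substrate at 25 h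
* amount of isomer of the product at 25 h, in percent of the substrate charged



From 2.00 h on, the substrate readings of the cedar run lie between 24.9% and 25.7%, with a scatter of 0.5 percentage points on each reading. The substrate lost by its last reading is 1.50 M, matching the 1.5 M of reagent charged, so the readings point to one reagent per substrate, with reagent as the limiting reagent. Conversion should then stop at the smaller of complete conversion and c_reagent/c_substrate: 75.0% for the cedar run and 50.0% for the new flask, the reagent ceiling.

Substrate is not turned, with 2.0 M in the new flask as in the cedar run. Reagent is, and going from 1.5 M to 1.00 M lowers the ceiling by 25 points. Time is turned too, from 5.00 h to 25 h, but it should add nothing. The cedar run was flat by 2.00 h, far short of 25 h, and the last reagent in the new flask meets a substrate surplus of 1.00 M against 0.500 M there, a pseudo-first-order tail that should run no slower. The cedar run's last reading has 99.1% of the converted substrate as isomer, so my own reckoning gives 50.0% conversion and about 49.5% isomer.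

The forecast, reading the plateau “with the reagent limiting, not as an equilibrium”, gives 50% conversion (47.5% to 52%) and 50% isomer (46.5% to 51.5%). The flask gives 50.0% conversion and 49.6% isomer.

    intermediate ⇌ isomer of the product (K = 270, k = 0.00500 s⁻¹)
    substrate + reagent → intermediate + by-product (k = 9.40 × 10⁻⁴ M⁻¹ s⁻¹)
    intermediate ⇌ target (K = 1.00, k = 0.0120 s⁻¹)

The flask has stopped at its ceiling of 50.0%. A neighbouring flask takes 0.50 M of substrate with reagent still at 1.00 M, which puts the ceiling at 100% and the reckoned isomer at 99.1%. That neighbour reaches 100% conversion and 99.3% isomer, ending with 0% of its substrate and 50% of its reagent left.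

The readings come from a simulation from invented constants; noise was put on by code.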